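## Structural features

The target is a germacranolide: a ten-membered carbocycle (ring A, C1–C10) fused across C6–C7 to an α-methylene-γ-butyrolactone (ring B: C6, C7, C11, C12 and the lactone oxygen, with C13 as the exocyclic methylene). Ring A carries an E-trisubstituted enoate at C1=C10 (ester carbon C14 on C10, C2 and C9 cis on the ring), a hydroxymethyl group (C15) on the sp3 carbon C4, and an angelate, (Z)-2-methylbut-2-enoate, on O8. Three of the four stereocentres are contiguous, C6 (R), C7 (S) and C8 (R): the lactone is trans-fused, O8 is cis to C11 on ring A, and O6 and O8 are 1,3-anti; the fourth, C4 (R), is separated from them by the C5 methylene. The fragile groups are the angelate (Z to E isomerisation), the α-methylene lactone (conjugate addition) and the C8 oxygen, which is γ to both the C12 and the C14 carbonyl and can relactonise whenever it is free; in ketone intermediates C7 is α to C6 and β to O8 (epimerisation, elimination). The real difficulty is twofold: closing a ten-membered ring while setting the remote C4 centre, and telling O6 from O8 so that one becomes the lactone and the other the angelate. The key step exploits the 1,4-relationship of O15 and O6 across the C4–C5 bond of ring A: C4 is α to the C15 carbonyl and C5 is α to the C6 carbonyl, so this ring bond joins two enol carbons and can be made by oxidative union of an enamine (C15/C4) with an enol silane (C6/C5).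

## Logic of the disconnections

**37 ⇒ 36 ⇒ 34 + 35.** Bonds cut: O15–Si, then the ester C–O bond on O8. The angelate is the group most easily damaged, so it goes on second to last, onto a free C8 hydroxyl while C15 is still masked. Gain: 34 carries only robust groups and 35 is commercial. Demand: acylation of a hindered secondary alcohol without Z to E isomerisation, and a final deprotection that is not basic.

**34 ⇒ 29.** Bond cut: C11=C13. The exocyclic methylene is a Michael acceptor that would not survive hydride, amine or alkoxide steps, so it is added to the finished lactone. Gain: a saturated lactone. Demand: enolisation of the lactone (the most acidic C–H present) next to the C14 enoate, with O8 masked in the flask so that no alkoxide sits beside two carbonyl groups.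

**29 ⇒ 28 ⇒ 26.** Bonds cut: the acetyl C–O bond on O8, the lactone C12–O6 bond and the C6–H bond. In 26 the free C8 hydroxyl is 1,3 to the C6 ketone. A hydride delivered from a hemiacetal on O8 sets C6 anti to C8 and at the same time caps O8 as an ester, so that only O6 can close on C12. Gain: C6 and ring B are traced back to a ketone and a methyl ester, and O6 is differentiated from O8. Demand: the free C8 hydroxyl must not lactonise before it has done its work, and the acetate must later come off without O8 taking over the lactone.

**26 ⇒ 25 ⇒ 24 ⇒ 23.** Bonds cut: O8–Si (retrosynthetically restored), O15–Si, and the C15–H bond (alcohol back to aldehyde). Gain: 23 is the direct product of ring closure. Demand: reduction of an aldehyde beside a ketone, and two silyl ethers of clearly different acid lability.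

**23 ⇒ 22 (key).** Bond cut: C4–C5 of ring A. Both carbons are enol carbons of latent carbonyls, so the bond is an oxidative enamine–enol silane union. Gain: ring A opens to an acyclic chain whose only stereocentres, C7 and C8, come from the chiral pool; one ring, one C–C bond and C4 are made together. Demand: the oxidant must take the enamine before the enol silane, closure must beat oligomerisation, and the catalyst must set C4. In 22 the enol ether is a tert-butyldimethylsilyl ether and not a trimethylsilyl ether, because it has to survive the unveiling of the aldehyde and hours in a wet, acidic, oxidising medium.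

**22 ⇒ 21 ⇒ 18.** Bonds cut: the second C15–O bond (aldehyde back to alcohol) and the enol O–Si bond (back to the methyl ketone). An aldehyde cannot be present when the ketone is enolised, and an enol silane does not survive removal of an ordinary hydroxyl protecting group; the hydroxyl is therefore masked only in the flask. Demand: enolisation toward C5 and not C7, without a free enolate, and an oxidation that leaves the enol silane alone.

**18 ⇒ 16.** Functional-group change at C5–C6: the methyl ketone comes from a terminal alkyne. A C6 ketone would react with the C10 phosphonate carbanion (five-membered olefination), form a lactol with a C9 hydroxyl and participate in displacement at C9; the alkyne does none of this. Demand: Markovnikov hydration that spares the C8 silyl ether and the enoate.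

**16 ⇒ 12 + 15.** Bond cut: C1=C10, by olefination. Gain: two fragments of similar size. Demand: E-geometry at a trisubstituted enoate.

**12 ⇒ 9 + 10.** Bond cut: C9–C10. Demand: displacement at a β-branched, β-oxygenated primary carbon, hence a triflate.

**9 ⇒ 8 ⇒ 7 ⇒ 5.** Bonds cut: O9–Si; the C12 ester back to a vinyl group; C5≡C6 back to the ester carbonyl of 5 (C5–C6 bond). The alkyne is made before the C12 ester so that the molecule never holds two esters needing differentiation. Demand: no epimerisation of C7 at the aldehyde stage, and alkene-selective ozonolysis.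

**5 ⇒ 4 ⇒ 3 ⇒ 1 + 2.** Bonds cut: two O–Si bonds, one C–H pair at C9 (ester to alcohol), and the C7–C11 bond. The anti alkylation of the malate dianion sets C7 relative to the existing C8 carbinol. Demand: reduction of the ester next to the hydroxyl only.

**15 ⇒ 14 ⇒ 13.** C1–C4 and C15 come from a symmetric diol by monosilylation and oxidation.

## Other disconnections considered

**Alternative 1:** The cut is C5–C6, with the lactone C12–O bond opened in the same move and C15 carried as an exocyclic methylene on C4. In the forward sense the allylsilane aldehyde A2 with BF3·OEt2 would close ring A by attack of the allylsilane terminus C5 on the C6 aldehyde; the C6 alkoxide would then acylate on the C12 ester to give the lactone A1.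
- In favour: Lewis-acid allylsilane–aldehyde closures are an established route to medium and large carbocycles, no oxidant is needed, and ring B forms in the same operation. For an aldehyde with anti α-substituent and β-alkoxy group, 1,2- and 1,3-induction both point to the (6R) carbinol. On reliability of the ring-forming reaction type and on control of C6, this plan is the better one.
- Against: C4 stays sp2, so its configuration must be made later by hydroboration of a 1,1-disubstituted alkene on a flexible ten-membered ring, with nothing in A1 that clearly differentiates the faces and with the C1=C10 enoate present. The α-branched β-alkoxy aldehyde of A2 may epimerise at C7 or eliminate under the Lewis acid.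
- Comparison: structurally it leaves the one isolated stereocentre unsolved, where the chosen plan sets it in the ring closure. Mechanistically it is a precedented polar closure against an unprecedented radical-cation closure. Step count is about equal, since what A1 saves on the lactone is spent on C15.

**Alternative 2:** The cut is C8–C9 after reconnecting C1 to C6, so ring A comes from a six-membered ring by [3,3] ring expansion. Forward: the cis-dialkenylcyclohexanol A4 with KH and 18-crown-6 gives the C6 potassium alkoxide, which rearranges (C8–C9 formed, C1–C6 broken) to a ten-membered enolate, trapped with Me3SiCl as the enol silane A3.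
- In favour: ring expansion needs no high dilution and is a known way to cyclodecenones. A chair transition state would transfer chirality to C8 and give the ring-cis C1=C10 alkene, and C4 can be set on a six-membered ring, where facial control is easier. For making the ten-membered ring itself this plan is the better one.
- Against: A3 lacks C11–C13, so C7 must be alkylated on the ring and its configuration set there. C14 is at the alcohol level, C6 must be reduced without a free directing hydroxyl, and A4 needs three stereocentres, one a quaternary carbinol bearing a defined (E)-alkoxyvinyl group. A cis-dialkenyl substrate can also react through a boat, which would scramble the stereochemical outcome.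
- Comparison: the chosen plan has C7 and C8 fixed from the chiral pool before ring closure, whereas here C7 comes after. The mechanism is concerted and predictable, against a radical cation. Step economy is worse because of the oxidation-level and substituent work after A3.

**Alternative 3:** The cut is C2–C3 after inserting a carboxylate between them: ring contraction of a twelve-membered lactone. Forward: Pd(PPh3)4 ionises the allylic C2–O bond of the lactone A6, the α-sulfonyl carboxylate loses CO2, and the C3 carbanion recombines with the allyl terminus C2 to give the carbocycle A5.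
- In favour: the ring-closing event before it is a twelve-membered lactonisation, which is easier than direct ten-membered carbocyclisation. The C–C bond then forms within an ion pair without dilution, and ring B and all four stereocentres are in place beforehand. In having every stereocentre set before ring formation, this plan is the better one.
- Against: the allyl cation can lose its alkene geometry or be attacked at the C10 end. The sulfonyl group must be removed reductively at the end in the presence of an enoate and a lactone, which is hard to reconcile. C4 needs separate asymmetric chemistry next to the sulfonylacetate.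
- Comparison: structurally complete but burdened with an activating group. The mechanism is known zerovalent-palladium chemistry, against new chemistry. Step economy is worse by the steps that put the sulfone in and take it out.

Key step: step 14

Remarks on the chemistry:
- Locants are germacrane locants (ring A C1–C10; C11–C13 on C7; C14 on C10; C15 on C4).
- Stereochemical bookkeeping: (S)-malate supplies C8 (R in the target), anti alkylation supplies C7, and 22 and 23 carry both centres in the arrangement of the target; 23 is (4R).
- Assumption: the (2S,5S)-enantiomer of the imidazolidinone exposes the Si face of C4 in the E-enamine radical cation (benzyl group over the Re face), which leads to (4R); if the facial sense were the reverse, the (2R,5R)-enantiomer would be used with nothing else changed.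

## Steps

Step 1
Reactants: 1 dimethyl (S)-malate; 2 allyl bromide
Product: 3 dimethyl (2S,3R)-2-hydroxy-3-(prop-2-en-1-yl)butanedioate
Conditions: LiN(SiMe3)2 (2.1 equiv), THF, −78 → −20 °C; then 2, −78 → −10 °C
Reagents that add atoms: none
Why: Fráter–Seebach alkylation: the chelated lithium alkoxide-enolate is alkylated on the face anti to the C2 oxygen, which should give mainly the anti (2S,3R) product and so fixes C8 (the malate carbinol) and C7.

Step 2
Reactants: 3 dimethyl (2S,3R)-2-hydroxy-3-(prop-2-en-1-yl)butanedioate
Product: 4 methyl (2R,3S)-3,4-dihydroxy-2-(prop-2-en-1-yl)butanoate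
Conditions: BH3·SMe2 (1.0 equiv), NaBH4 (5 mol %), THF, 0 °C → rt; MeOH quench
Reagents that add atoms: none
Why: Hydroxyl-directed borane reduction of an α-hydroxy ester: the C2 oxygen binds boron and hydride is delivered within a five-membered chelate to the adjacent ester only, so the distal ester (future C6) is kept; with one equivalent of borane the alkoxyborane forms first and hydroboration of the allyl group should stay minor.

Step 3
Reactants: 4 methyl (2R,3S)-3,4-dihydroxy-2-(prop-2-en-1-yl)butanoate
Product: 5 methyl (2R,3S)-3,4-bis(tert-butyldimethylsilyloxy)-2-(prop-2-en-1-yl)butanoate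
Conditions: t-BuMe2SiOTf (2.4 equiv), 2,6-lutidine, CH2Cl2, −78 → 0 °C
Reagents that add atoms: tert-butyldimethylsilyl trifluoromethanesulfonate, CC(C)(C)[Si](C)(C)OS(=O)(=O)C(F)(F)F
Why: Silylation of both hydroxyls, done at once on the crude diol because the free primary hydroxyl would otherwise close onto the ester as a γ-lactone.

Step 4
Reactants: 5 methyl (2R,3S)-3,4-bis(tert-butyldimethylsilyloxy)-2-(prop-2-en-1-yl)butanoate
Product: 7 (3S,4S)-4,5-bis(tert-butyldimethylsilyloxy)-3-(prop-2-en-1-yl)pent-1-yne, via aldehyde 6 (not isolated)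
Conditions: i-Bu2AlH (1.1 equiv), CH2Cl2, −78 °C; then MeOH, dimethyl (1-diazo-2-oxopropyl)phosphonate, K2CO3, −78 °C → rt
Reagents that add atoms: dimethyl (1-diazo-2-oxopropyl)phosphonate, COP(=O)(OC)C(=[N+]=[N-])C(C)=O
Why: Partial ester reduction (the aluminium acetal is stable at −78 °C) followed in the same flask by Seyferth–Gilbert homologation with the Ohira–Bestmann reagent; the diazo carbon becomes C5, and the alkyne is a base-stable latent C6 methyl ketone.

Step 5
Reactants: 7 (3S,4S)-4,5-bis(tert-butyldimethylsilyloxy)-3-(prop-2-en-1-yl)pent-1-yne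
Product: 8 methyl (3S,4S)-4,5-bis(tert-butyldimethylsilyloxy)-3-ethynylpentanoate
Conditions: O3, NaOH (2.5 M in MeOH), CH2Cl2, −78 °C, to the alkene end point
Reagents that add atoms: ozone, [O-][O+]=O; methanol, CO
Why: Ozonolysis in basic methanol turns a terminal alkene directly into the methyl ester with one carbon less (the hemiacetal of the aldehyde is oxidised by ozone); the alkene reacts far faster than the terminal alkyne.

Step 6
Reactants: 8 methyl (3S,4S)-4,5-bis(tert-butyldimethylsilyloxy)-3-ethynylpentanoate
Product: 9 methyl (3S,4S)-4-(tert-butyldimethylsilyloxy)-3-ethynyl-5-hydroxypentanoate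
Conditions: HF·pyridine, pyridine, THF, 0 °C → rt
Reagents that add atoms: none
Why: Selective desilylation: the primary silyl ether is cleaved well before the hindered secondary one under buffered fluoride, and these conditions should not lactonise the δ-hydroxy ester.

Step 7
Reactants: 9 methyl (3S,4S)-4-(tert-butyldimethylsilyloxy)-3-ethynyl-5-hydroxypentanoate; 10 trimethyl phosphonoacetate
Product: 12 dimethyl (4R,5S)-4-(tert-butyldimethylsilyloxy)-2-(dimethoxyphosphoryl)-5-ethynylheptanedioate (C2 epimers), via triflate 11 (not isolated)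
Conditions: Tf2O, 2,6-lutidine, CH2Cl2, −78 °C; the cold solution is then added to 10 (2.5 equiv), NaH (2.4 equiv), 15-crown-5, THF, −20 → 0 °C
Reagents that add atoms: trifluoromethanesulfonic anhydride, O=S(=O)(OS(=O)(=O)C(F)(F)F)C(F)(F)F (atoms kept in 11 only)
Why: SN2 alkylation of the sodium phosphonoacetate carbanion; a triflate is used because the β-branched, β-silyloxy primary carbon C9 would be too slow as a halide, and the excess of soft carbanion should outrun participation by the ester carbonyl and suppress dialkylation.

Step 8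
Reactants: 13 pentane-1,5-diol
Product: 14 5-(triethylsilyloxy)pentan-1-ol
Conditions: Et3SiCl (0.33 equiv), imidazole, CH2Cl2, 0 °C, diol in threefold excess
Reagents that add atoms: chlorotriethylsilane, CC[Si](CC)(CC)Cl
Why: Statistical monosilylation of a symmetric diol; the excess diol is removed by aqueous wash.

Step 9
Reactants: 14 5-(triethylsilyloxy)pentan-1-ol
Product: 15 5-(triethylsilyloxy)pentanal
Conditions: SO3·pyridine, DMSO, i-Pr2NEt, CH2Cl2, 0 °C
Reagents that add atoms: none
Why: Parikh–Doering oxidation of the primary alcohol; the basic medium leaves the acid-labile triethylsilyl ether intact.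

Step 10
Reactants: 12 dimethyl (4R,5S)-4-(tert-butyldimethylsilyloxy)-2-(dimethoxyphosphoryl)-5-ethynylheptanedioate; 15 5-(triethylsilyloxy)pentanal
Product: 16 methyl (2E)-2-[(2R,3S)-2-(tert-butyldimethylsilyloxy)-3-ethynyl-5-methoxy-5-oxopentyl]-7-(triethylsilyloxy)hept-2-enoate
Conditions: LiCl, DBU, MeCN, 0 °C → rt
Reagents that add atoms: none
Why: Horner–Wadsworth–Emmons olefination under mild lithium chloride/amine conditions; the α-substituted phosphonoacetate should give mainly the E-enoate (ester trans to the new chain), which is the ring-cis arrangement of C2 and C9 needed later, and the alkyne, unlike a C6 ketone, cannot react with the phosphonate carbanion.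

Step 11
Reactants: 16 methyl (2E)-2-[(2R,3S)-2-(tert-butyldimethylsilyloxy)-3-ethynyl-5-methoxy-5-oxopentyl]-7-(triethylsilyloxy)hept-2-enoate
Product: 18 methyl (2E)-2-[(2R,3R)-3-acetyl-2-(tert-butyldimethylsilyloxy)-5-methoxy-5-oxopentyl]-7-hydroxyhept-2-enoate, via ketone silyl ether 17 (not isolated)
Conditions: (Ph3P)AuNTf2 (2 mol %), MeOH/H2O (10:1), 40 °C; then pyridinium p-toluenesulfonate, rt
Reagents that add atoms: water, O
Why: Markovnikov hydration of the terminal alkyne catalysed by monovalent gold gives the C6 methyl ketone (attack at C6 is also favoured by 5-exo participation of the C12 ester carbonyl); the mild acid in methanol then removes only the primary triethylsilyl ether.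

Step 12
Reactants: 18 methyl (2E)-2-[(2R,3R)-3-acetyl-2-(tert-butyldimethylsilyloxy)-5-methoxy-5-oxopentyl]-7-hydroxyhept-2-enoate
Product: 21 methyl (2E)-2-[(2R,3R)-2-(tert-butyldimethylsilyloxy)-3-[1-(tert-butyldimethylsilyloxy)ethenyl]-5-methoxy-5-oxopentyl]-7-hydroxyhept-2-enoate, via trimethylsilyl ether 19 (not isolated), via bis-silyl compound 20 (not isolated)
Conditions: Me3SiCl (1.1 equiv), Et3N, CH2Cl2, 0 °C; t-BuMe2SiOTf (1.3 equiv), −78 → 0 °C; then K2CO3, MeOH, 0 °C, short
Reagents that add atoms: tert-butyldimethylsilyl trifluoromethanesulfonate, CC(C)(C)[Si](C)(C)OS(=O)(=O)C(F)(F)F; chlorotrimethylsilane, C[Si](C)(C)Cl (atoms kept in 19 and 20 only)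
Why: Soft enolisation (silyl triflate and amine) removes the unhindered C5 methyl proton in preference to the tertiary C7 proton and gives the terminal enol silane without a free enolate that could expel the C8 silyloxy group or attack the C12 ester; the C15 hydroxyl is masked meanwhile as a trimethylsilyl ether, which brief carbonate methanolysis removes while the bulkier enol and secondary silyl ethers stay.

Step 13
Reactants: 21 methyl (2E)-2-[(2R,3R)-2-(tert-butyldimethylsilyloxy)-3-[1-(tert-butyldimethylsilyloxy)ethenyl]-5-methoxy-5-oxopentyl]-7-hydroxyhept-2-enoate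
Product: 22 methyl (2E)-2-[(2R,3R)-2-(tert-butyldimethylsilyloxy)-3-[1-(tert-butyldimethylsilyloxy)ethenyl]-5-methoxy-5-oxopentyl]-7-oxohept-2-enoate
Conditions: SO3·pyridine, DMSO, i-Pr2NEt, CH2Cl2, 0 °C; used at once
Reagents that add atoms: none
Why: Parikh–Doering oxidation; the medium is basic and free of acids and strong electrophiles, so the enol silane should survive while the primary alcohol becomes the aldehyde.

Step 14
Reactants: 22 methyl (2E)-2-[(2R,3R)-2-(tert-butyldimethylsilyloxy)-3-[1-(tert-butyldimethylsilyloxy)ethenyl]-5-methoxy-5-oxopentyl]-7-oxohept-2-enoate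
Product: 23 methyl (1E,4R,7R,8R)-8-(tert-butyldimethylsilyloxy)-4-formyl-7-(2-methoxy-2-oxoethyl)-6-oxocyclodec-1(10)-ene-10-carboxylate
Conditions: (2S,5S)-5-benzyl-2-tert-butyl-3-methylimidazolidin-4-one·CF3CO2H (1.0 equiv), (NH4)2Ce(NO3)6 (2.5 equiv), NaHCO3 (3 equiv), H2O (3 equiv), 1,2-dimethoxyethane, −20 °C; 22 added by syringe pump over 12 h to a final 1 mM
Reagents that add atoms: water, O (supplies the aldehyde oxygen when the iminium ion is hydrolysed)
Why: Proposed new method: the amine condenses with the unbranched C15 aldehyde of 22 to an E-enamine, one-electron oxidation by tetravalent cerium (much easier for the enamine than for the enol silane) gives a 3π-electron radical cation that is electrophilic at C4, this adds to the unsubstituted C5 terminus of the electron-rich C5=C6 enol silane, the α-silyloxy radical at C6 is oxidised to a silyloxocarbenium ion that gives up silicon to water, and hydrolysis of the iminium ion returns the aldehyde and the amine. The closest known reactions are the intermolecular organocatalytic singly-occupied-orbital α-enolation of aldehydes with enol silanes and the cyclisations of the same radical cations onto allylsilanes and arenes to five- to seven-membered rings; a ten-membered closure has not been shown. Ring A closes in the 10-endo-trig mode: C4 bonds to the terminal carbon of the C5=C6 double bond, whose other carbon lies inside the new ring. The new C4 stereocentre is controlled by the catalyst and not by C7 or C8: the tert-butyl group fixes the enamine rotamer, the benzyl group covers the Re face of C4, C5 bonds to the Si face, and this gives (4R). Chemoselectivity rests on the low oxidation potential of the enamine and on polarity matching, the electron-rich enol silane being the partner of the electrophilic radical while the electron-poor C1=C10 enoate (which could only give four- or five-membered rings) is left alone. Cyclisation over oligomerisation is secured by syringe-pump addition to about 1 mM with a full equivalent of amine so that enamine formation stays fast, and is helped by the turn that the ring-cis C1=C10 alkene and the C7/C8 substituents put into the chain. The tert-butyldimethylsilyl enol ether is used because it should survive the wet, acidic medium for the hours of slow addition, and NaHCO3 buffers the nitric acid set free. The α-branched aldehyde of 23 is too hindered to form an enamine with this amine, so C4 should not epimerise.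

Step 15
Reactants: 23 methyl (1E,4R,7R,8R)-8-(tert-butyldimethylsilyloxy)-4-formyl-7-(2-methoxy-2-oxoethyl)-6-oxocyclodec-1(10)-ene-10-carboxylate
Product: 24 methyl (1E,4R,7R,8R)-8-(tert-butyldimethylsilyloxy)-4-(hydroxymethyl)-7-(2-methoxy-2-oxoethyl)-6-oxocyclodec-1(10)-ene-10-carboxylate
Conditions: NaBH4 (0.5 equiv), MeOH/CH2Cl2, −78 °C
Reagents that add atoms: none
Why: Chemoselective hydride reduction of the aldehyde beside the hindered C6 ketone and the esters at low temperature, done directly on crude 23 so that C4 has no time to epimerise.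

Step 16
Reactants: 24 methyl (1E,4R,7R,8R)-8-(tert-butyldimethylsilyloxy)-4-(hydroxymethyl)-7-(2-methoxy-2-oxoethyl)-6-oxocyclodec-1(10)-ene-10-carboxylate
Product: 25 methyl (1E,4R,7R,8R)-8-(tert-butyldimethylsilyloxy)-4-[(tert-butyldiphenylsilyloxy)methyl]-7-(2-methoxy-2-oxoethyl)-6-oxocyclodec-1(10)-ene-10-carboxylate
Conditions: t-BuPh2SiCl, imidazole, CH2Cl2, 0 °C → rt
Reagents that add atoms: tert-butyl(chloro)diphenylsilane, CC(C)(C)[Si](Cl)(c1ccccc1)c1ccccc1
Why: Silylation of the primary hydroxyl (the open hydroxy ketone reacts, a tertiary hemiketal hydroxyl does not); this group outlasts acid removal of the C8 silyl ether and comes off at the end without base.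

Step 17
Reactants: 25 methyl (1E,4R,7R,8R)-8-(tert-butyldimethylsilyloxy)-4-[(tert-butyldiphenylsilyloxy)methyl]-7-(2-methoxy-2-oxoethyl)-6-oxocyclodec-1(10)-ene-10-carboxylate
Product: 26 methyl (1E,4R,7R,8R)-4-[(tert-butyldiphenylsilyloxy)methyl]-8-hydroxy-7-(2-methoxy-2-oxoethyl)-6-oxocyclodec-1(10)-ene-10-carboxylate
Conditions: HF·pyridine, THF, 0 °C → rt, monitored
Reagents that add atoms: none
Why: Under mildly acidic fluoride a tert-butyldimethylsilyl ether is cleaved much faster than a tert-butyldiphenylsilyl ether; the β-hydroxy ketone is taken on crude so that the free C8 hydroxyl has little time to close onto the C12 or C14 ester.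

Step 18
Reactants: 26 methyl (1E,4R,7R,8R)-4-[(tert-butyldiphenylsilyloxy)methyl]-8-hydroxy-7-(2-methoxy-2-oxoethyl)-6-oxocyclodec-1(10)-ene-10-carboxylate
Product: 28 methyl (1E,4R,6R,7S,8R)-8-acetoxy-15-(tert-butyldiphenylsilyloxy)germacr-1(10)-en-12,6-olid-14-oate, via hydroxy acetate 27 (not isolated)
Conditions: MeCHO (10 equiv), SmI2 (0.3 equiv), THF, −10 °C; then camphorsulfonic acid (cat.), CH2Cl2, rt
Reagents that add atoms: acetaldehyde, CC=O
Why: Evans–Tishchenko reduction: the C8 hydroxyl forms a samarium-bound hemiacetal with acetaldehyde and hydride shifts from it to C6 through a chair-like cyclic transition state, which should give the 1,3-anti (6R) carbinol and leave O8 as its acetate; only O6 is then free to close onto the C12 methyl ester, giving the trans-fused lactone.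

Step 19
Reactants: 28 methyl (1E,4R,6R,7S,8R)-8-acetoxy-15-(tert-butyldiphenylsilyloxy)germacr-1(10)-en-12,6-olid-14-oate
Product: 29 methyl (1E,4R,6R,7R,8R)-15-(tert-butyldiphenylsilyloxy)-8-hydroxygermacr-1(10)-en-12,6-olid-14-oate
Conditions: K2CO3 (0.3 equiv), MeOH, 0 °C, short; acetic acid quench
Reagents that add atoms: none
Why: Carbonate-catalysed transesterification of the secondary acetate with methanol; the γ-lactone is favoured over its open methyl ester, and low temperature and short contact are meant to keep the freed C8 hydroxyl from exchanging with the lactone.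

Step 20
Reactants: 29 methyl (1E,4R,6R,7R,8R)-15-(tert-butyldiphenylsilyloxy)-8-hydroxygermacr-1(10)-en-12,6-olid-14-oate
Product: 34 methyl (1E,4R,6R,7R,8R)-15-(tert-butyldiphenylsilyloxy)-8-hydroxygermacra-1(10),11(13)-dien-12,6-olid-14-oate, via trimethylsilyl ether 30 (not isolated), via Mannich base 31 (not isolated), via ammonium iodide 32 (not isolated), via silylated methylene lactone 33 (not isolated)
Conditions: LiN(SiMe3)2 (1.05 equiv), THF, −78 °C, then Me3SiCl (1.05 equiv); LiN(SiMe3)2 (1.2 equiv), −78 °C; N,N-dimethylmethyleneiminium iodide, −78 °C → rt; MeI, rt; NaHCO3 (aq), rt; citric acid, MeOH, 0 °C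
Reagents that add atoms: N,N-dimethylmethyleneiminium iodide, C=[N+](C)C.[I-]; iodomethane, CI (atoms kept in 32 only); chlorotrimethylsilane, C[Si](C)(C)Cl (atoms kept in 30 to 33 only)
Why: Eschenmoser methylenation: the lactone α-protons are the most acidic C–H bonds present, so the lithium enolate forms at C11 and undergoes a Mannich reaction, and quaternisation followed by E1cB elimination gives the α-methylene lactone; O8 is silylated in the flask first so that no lithium alkoxide sits next to the lactone and the C14 ester.

Step 21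
Reactants: 34 methyl (1E,4R,6R,7R,8R)-15-(tert-butyldiphenylsilyloxy)-8-hydroxygermacra-1(10),11(13)-dien-12,6-olid-14-oate; 35 (Z)-2-methylbut-2-enoic acid (angelic acid)
Product: 36 methyl (1E,4R,6R,7S,8R)-15-(tert-butyldiphenylsilyloxy)-8-[(Z)-2-methylbut-2-enoyloxy]germacra-1(10),11(13)-dien-12,6-olid-14-oate
Conditions: 35, 2,4,6-trichlorobenzoyl chloride, Et3N, toluene, rt; then 34, 75 °C
Reagents that add atoms: none
Why: Yamaguchi-type esterification through the mixed anhydride, run without a nucleophilic pyridine catalyst because such catalysts isomerise the Z-acyl group to the E form; the alcohol attacks the less hindered angeloyl carbonyl.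

Step 22
Reactants: 36 methyl (1E,4R,6R,7S,8R)-15-(tert-butyldiphenylsilyloxy)-8-[(Z)-2-methylbut-2-enoyloxy]germacra-1(10),11(13)-dien-12,6-olid-14-oate
Product: 37 methyl (1E,4R,6R,7S,8R)-15-hydroxy-8-[(Z)-2-methylbut-2-enoyloxy]germacra-1(10),11(13)-dien-12,6-olid-14-oate
Conditions: HF·pyridine, THF, 0 °C → rt
Reagents that add atoms: none
Why: Fluoride cleavage of the primary silyl ether under mildly acidic, non-nucleophilic conditions that should leave the angelate geometry, the α-methylene lactone and the esters untouched.

## Compound list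

1 | dimethyl (S)-malate | COC(=O)C[C@H](O)C(=O)OC | starting material
2 | allyl bromide | C=CCBr | starting material
3 | dimethyl (2S,3R)-2-hydroxy-3-(prop-2-en-1-yl)butanedioate | COC(=O)[C@@H](O)[C@@H](CC=C)C(=O)OC | intermediate
4 | methyl (2R,3S)-3,4-dihydroxy-2-(prop-2-en-1-yl)butanoate | OC[C@@H](O)[C@@H](CC=C)C(=O)OC | intermediate
5 | methyl (2R,3S)-3,4-bis(tert-butyldimethylsilyloxy)-2-(prop-2-en-1-yl)butanoate | CC(C)(C)[Si](C)(C)OC[C@@H](O[Si](C)(C)C(C)(C)C)[C@@H](CC=C)C(=O)OC | intermediate
6 | (2R,3S)-3,4-bis(tert-butyldimethylsilyloxy)-2-(prop-2-en-1-yl)butanal | CC(C)(C)[Si](C)(C)OC[C@@H](O[Si](C)(C)C(C)(C)C)[C@@H](CC=C)C=O | intermediate (not isolated)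
7 | (3S,4S)-4,5-bis(tert-butyldimethylsilyloxy)-3-(prop-2-en-1-yl)pent-1-yne | CC(C)(C)[Si](C)(C)OC[C@@H](O[Si](C)(C)C(C)(C)C)[C@@H](CC=C)C#C | intermediate
8 | methyl (3S,4S)-4,5-bis(tert-butyldimethylsilyloxy)-3-ethynylpentanoate | CC(C)(C)[Si](C)(C)OC[C@@H](O[Si](C)(C)C(C)(C)C)[C@@H](CC(=O)OC)C#C | intermediate
9 | methyl (3S,4S)-4-(tert-butyldimethylsilyloxy)-3-ethynyl-5-hydroxypentanoate | OC[C@@H](O[Si](C)(C)C(C)(C)C)[C@@H](CC(=O)OC)C#C | intermediate
10 | trimethyl phosphonoacetate | COC(=O)CP(=O)(OC)OC | starting material
11 | methyl (3S,4S)-4-(tert-butyldimethylsilyloxy)-3-ethynyl-5-(trifluoromethylsulfonyloxy)pentanoate | O=S(=O)(OC[C@@H](O[Si](C)(C)C(C)(C)C)[C@@H](CC(=O)OC)C#C)C(F)(F)F | intermediate (not isolated)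
12 | dimethyl (4R,5S)-4-(tert-butyldimethylsilyloxy)-2-(dimethoxyphosphoryl)-5-ethynylheptanedioate (C2 epimers) | COC(=O)C(C[C@@H](O[Si](C)(C)C(C)(C)C)[C@@H](CC(=O)OC)C#C)P(=O)(OC)OC | intermediate
13 | pentane-1,5-diol | OCCCCCO | starting material
14 | 5-(triethylsilyloxy)pentan-1-ol | CC[Si](CC)(CC)OCCCCCO | intermediate
15 | 5-(triethylsilyloxy)pentanal | CC[Si](CC)(CC)OCCCCC=O | intermediate
16 | methyl (2E)-2-[(2R,3S)-2-(tert-butyldimethylsilyloxy)-3-ethynyl-5-methoxy-5-oxopentyl]-7-(triethylsilyloxy)hept-2-enoate | COC(=O)/C(C[C@@H](O[Si](C)(C)C(C)(C)C)[C@@H](CC(=O)OC)C#C)=C/CCCCO[Si](CC)(CC)CC | intermediate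
17 | methyl (2E)-2-[(2R,3R)-3-acetyl-2-(tert-butyldimethylsilyloxy)-5-methoxy-5-oxopentyl]-7-(triethylsilyloxy)hept-2-enoate | COC(=O)/C(C[C@@H](O[Si](C)(C)C(C)(C)C)[C@@H](CC(=O)OC)C(C)=O)=C/CCCCO[Si](CC)(CC)CC | intermediate (not isolated)
18 | methyl (2E)-2-[(2R,3R)-3-acetyl-2-(tert-butyldimethylsilyloxy)-5-methoxy-5-oxopentyl]-7-hydroxyhept-2-enoate | COC(=O)/C(C[C@@H](O[Si](C)(C)C(C)(C)C)[C@@H](CC(=O)OC)C(C)=O)=C/CCCCO | intermediate
19 | methyl (2E)-2-[(2R,3R)-3-acetyl-2-(tert-butyldimethylsilyloxy)-5-methoxy-5-oxopentyl]-7-(trimethylsilyloxy)hept-2-enoate | COC(=O)/C(C[C@@H](O[Si](C)(C)C(C)(C)C)[C@@H](CC(=O)OC)C(C)=O)=C/CCCCO[Si](C)(C)C | intermediate (not isolated)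
20 | methyl (2E)-2-[(2R,3R)-2-(tert-butyldimethylsilyloxy)-3-[1-(tert-butyldimethylsilyloxy)ethenyl]-5-methoxy-5-oxopentyl]-7-(trimethylsilyloxy)hept-2-enoate | COC(=O)/C(C[C@@H](O[Si](C)(C)C(C)(C)C)[C@@H](CC(=O)OC)C(=C)O[Si](C)(C)C(C)(C)C)=C/CCCCO[Si](C)(C)C | intermediate (not isolated)
21 | methyl (2E)-2-[(2R,3R)-2-(tert-butyldimethylsilyloxy)-3-[1-(tert-butyldimethylsilyloxy)ethenyl]-5-methoxy-5-oxopentyl]-7-hydroxyhept-2-enoate | COC(=O)/C(C[C@@H](O[Si](C)(C)C(C)(C)C)[C@@H](CC(=O)OC)C(=C)O[Si](C)(C)C(C)(C)C)=C/CCCCO | intermediate
22 | methyl (2E)-2-[(2R,3R)-2-(tert-butyldimethylsilyloxy)-3-[1-(tert-butyldimethylsilyloxy)ethenyl]-5-methoxy-5-oxopentyl]-7-oxohept-2-enoate (seco aldehyde with C6 enol silane) | COC(=O)/C(C[C@@H](O[Si](C)(C)C(C)(C)C)[C@@H](CC(=O)OC)C(=C)O[Si](C)(C)C(C)(C)C)=C/CCCC=O | intermediate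
23 | methyl (1E,4R,7R,8R)-8-(tert-butyldimethylsilyloxy)-4-formyl-7-(2-methoxy-2-oxoethyl)-6-oxocyclodec-1(10)-ene-10-carboxylate | O=C[C@@H]1CC/C=C(/C(=O)OC)C[C@@H](O[Si](C)(C)C(C)(C)C)[C@@H](CC(=O)OC)C(=O)C1 | intermediate
24 | methyl (1E,4R,7R,8R)-8-(tert-butyldimethylsilyloxy)-4-(hydroxymethyl)-7-(2-methoxy-2-oxoethyl)-6-oxocyclodec-1(10)-ene-10-carboxylate | OC[C@@H]1CC/C=C(/C(=O)OC)C[C@@H](O[Si](C)(C)C(C)(C)C)[C@@H](CC(=O)OC)C(=O)C1 | intermediate
25 | methyl (1E,4R,7R,8R)-8-(tert-butyldimethylsilyloxy)-4-[(tert-butyldiphenylsilyloxy)methyl]-7-(2-methoxy-2-oxoethyl)-6-oxocyclodec-1(10)-ene-10-carboxylate | CC(C)(C)[Si](c2ccccc2)(c3ccccc3)OC[C@@H]1CC/C=C(/C(=O)OC)C[C@@H](O[Si](C)(C)C(C)(C)C)[C@@H](CC(=O)OC)C(=O)C1 | intermediate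
26 | methyl (1E,4R,7R,8R)-4-[(tert-butyldiphenylsilyloxy)methyl]-8-hydroxy-7-(2-methoxy-2-oxoethyl)-6-oxocyclodec-1(10)-ene-10-carboxylate | CC(C)(C)[Si](c2ccccc2)(c3ccccc3)OC[C@@H]1CC/C=C(/C(=O)OC)C[C@@H](O)[C@@H](CC(=O)OC)C(=O)C1 | intermediate
27 | methyl (1E,4R,6R,7S,8R)-8-acetoxy-4-[(tert-butyldiphenylsilyloxy)methyl]-6-hydroxy-7-(2-methoxy-2-oxoethyl)cyclodec-1(10)-ene-10-carboxylate | CC(C)(C)[Si](c2ccccc2)(c3ccccc3)OC[C@@H]1CC/C=C(/C(=O)OC)C[C@@H](OC(C)=O)[C@@H](CC(=O)OC)[C@H](O)C1 | intermediate (not isolated)
28 | methyl (1E,4R,6R,7S,8R)-8-acetoxy-15-(tert-butyldiphenylsilyloxy)germacr-1(10)-en-12,6-olid-14-oate | C1C(=O)O[C@@H]2C[C@H](CO[Si](c3ccccc3)(c4ccccc4)C(C)(C)C)CC/C=C(/C(=O)OC)C[C@@H](OC(C)=O)[C@@H]12 | intermediate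
29 | methyl (1E,4R,6R,7R,8R)-15-(tert-butyldiphenylsilyloxy)-8-hydroxygermacr-1(10)-en-12,6-olid-14-oate | C1C(=O)O[C@@H]2C[C@H](CO[Si](c3ccccc3)(c4ccccc4)C(C)(C)C)CC/C=C(/C(=O)OC)C[C@@H](O)[C@@H]12 | intermediate
30 | methyl (1E,4R,6R,7S,8R)-15-(tert-butyldiphenylsilyloxy)-8-(trimethylsilyloxy)germacr-1(10)-en-12,6-olid-14-oate | C1C(=O)O[C@@H]2C[C@H](CO[Si](c3ccccc3)(c4ccccc4)C(C)(C)C)CC/C=C(/C(=O)OC)C[C@@H](O[Si](C)(C)C)[C@@H]12 | intermediate (not isolated)
31 | methyl (1E,4R,6R,7S,8R)-15-(tert-butyldiphenylsilyloxy)-13-(dimethylamino)-8-(trimethylsilyloxy)germacr-1(10)-en-12,6-olid-14-oate (C11 epimers) | CN(C)CC1C(=O)O[C@@H]2C[C@H](CO[Si](c3ccccc3)(c4ccccc4)C(C)(C)C)CC/C=C(/C(=O)OC)C[C@@H](O[Si](C)(C)C)[C@@H]12 | intermediate (not isolated)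
32 | trimethylammonium iodide from N-methylation of 31 | C[N+](C)(C)CC1C(=O)O[C@@H]2C[C@H](CO[Si](c3ccccc3)(c4ccccc4)C(C)(C)C)CC/C=C(/C(=O)OC)C[C@@H](O[Si](C)(C)C)[C@@H]12.[I-] | intermediate (not isolated)
33 | methyl (1E,4R,6R,7S,8R)-15-(tert-butyldiphenylsilyloxy)-8-(trimethylsilyloxy)germacra-1(10),11(13)-dien-12,6-olid-14-oate | C=C1C(=O)O[C@@H]2C[C@H](CO[Si](c3ccccc3)(c4ccccc4)C(C)(C)C)CC/C=C(/C(=O)OC)C[C@@H](O[Si](C)(C)C)[C@@H]12 | intermediate (not isolated)
34 | methyl (1E,4R,6R,7R,8R)-15-(tert-butyldiphenylsilyloxy)-8-hydroxygermacra-1(10),11(13)-dien-12,6-olid-14-oate | C=C1C(=O)O[C@@H]2C[C@H](CO[Si](c3ccccc3)(c4ccccc4)C(C)(C)C)CC/C=C(/C(=O)OC)C[C@@H](O)[C@@H]12 | intermediate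
35 | (Z)-2-methylbut-2-enoic acid (angelic acid) | C/C=C(/C)C(=O)O | starting material
36 | methyl (1E,4R,6R,7S,8R)-15-(tert-butyldiphenylsilyloxy)-8-[(Z)-2-methylbut-2-enoyloxy]germacra-1(10),11(13)-dien-12,6-olid-14-oate | C=C1C(=O)O[C@@H]2C[C@H](CO[Si](c3ccccc3)(c4ccccc4)C(C)(C)C)CC/C=C(/C(=O)OC)C[C@@H](OC(=O)/C(C)=C\C)[C@@H]12 | intermediate
37 | methyl (1E,4R,6R,7S,8R)-15-hydroxy-8-[(Z)-2-methylbut-2-enoyloxy]germacra-1(10),11(13)-dien-12,6-olid-14-oate | C=C1C(=O)O[C@@H]2C[C@H](CO)CC/C=C(/C(=O)OC)C[C@@H](OC(=O)/C(C)=C\C)[C@@H]12 | target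

## Step count and least certain steps

Total: 22 steps. Longest linear sequence: 20 steps (steps 1–7 and 10–22; steps 8 and 9 make the aldehyde 15 on a side branch).

**Step 14 (key step, new method).** Most likely to go wrong: oligomerisation instead of end-to-end closure; hydrolysis or direct oxidation of the enol silane before it is attacked; trapping of the radical by nitrate; loss of facial control at C4 if the macrocyclic transition state overrides the catalyst; loss of C7 configuration by deprotonation of the oxocarbenium ion. A ten-membered ring gains nothing entropically and the reaction has no macrocyclic precedent.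
Fallback (known chemistry: C4–C5 made between two molecules, ring A closed at C1=C10): it sets out from 12 and comes back at 28. Gold-catalysed hydration of 12 would give the methyl ketone F1, and soft enolisation (t-BuMe2SiOTf, Et3N) the enol silane F2. The known intermolecular organocatalytic α-enolation of hex-5-enal with F2 (same amine and (NH4)2Ce(NO3)6) would give the keto aldehyde F3, with C4 set by the catalyst. Reduction with NaBH4 to the alcohol F4, silylation to the tert-butyldiphenylsilyl ether F5 and removal of the C8 silyl group with HF·pyridine would give the β-hydroxy ketone F6. Evans–Tishchenko reduction would give the hydroxy acetate F7, which closes to the acyclic lactone F8, so that no ketone remains to react with the phosphonate. Ozonolysis of the terminal alkene (O3; PPh3) would give the aldehyde F9, and a macrocyclic Horner–Wadsworth–Emmons reaction (LiCl, i-Pr2NEt, MeCN, high dilution) would close ring A to 28.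

**Step 18.** Most likely to go wrong: closure of the free C8 hydroxyl onto the C12 or C14 ester before or during the reduction; migration of the acetyl group from O8 to O6; retro-aldol opening of the ring under Lewis acid.
Fallback: it sets out from 25 and comes back at 34. The C6 ketone is reduced under reagent control with the C8 silyl ether still in place (Corey–Bakshi–Shibata reduction with (S)-1-methyl-3,3-diphenyltetrahydro-1H,3H-pyrrolo[1,2-c][1,3,2]oxazaborole and catecholborane; the branched C7 side acts as the large group), which should give the (6R) alcohol F10. This closes with mild acid to the silyl-protected lactone F11. Eschenmoser methylenation then needs no extra protection and passes through the Mannich base F12 and the ammonium iodide F13 to the methylene lactone F14. HF·pyridine removes the C8 silyl group and returns 34. This path never has a free C8 hydroxyl next to a ketone or an open ester, at the price of giving up the 1,3-anti hydride delivery.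

**Step 19.** Most likely to go wrong: exchange of the lactone from O6 to the freed O8 (or closure of O8 onto C14) under the basic methanolysis, because O8 is cis to C11 and γ to both carbonyls.
Fallback: it sets out from 26 and comes back at 29. The Evans–Tishchenko reduction is run with 4-oxopentanal in place of acetaldehyde, giving the hydroxy levulinate F15 and, after lactonisation, the levulinate lactone F16. Hydrazine acetate in pyridine/acetic acid then removes the levulinate by hydrazone formation and intramolecular acyl transfer near neutrality, giving 29 without any alkoxide.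

**Step 7.** Most likely to go wrong: slow displacement at the β-branched, β-silyloxy carbon C9, so that ionisation of the triflate with participation by the C12 ester carbonyl or the silyl ether oxygen competes.
Fallback: it sets out from 9 and comes back at 12, with no SN2 step at C9. Parikh–Doering oxidation of 9 would give the aldehyde F17; Knoevenagel condensation with 10 (TiCl4, N-methylmorpholine) the alkylidene phosphonoacetate F18; and conjugate hydride reduction of the activated double bond (NaBH4, MeOH, 0 °C) gives 12.

**Step 10.** Most likely to go wrong: poor E/Z selectivity, since α-branched phosphonoacetates are less selective than unsubstituted ones, and only the E-isomer places C2 and C9 cis.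
Fallback: it sets out from 9 (through the triflate 11) and comes back at 16. Methyl (triphenylphosphoranylidene)acetate (2 equiv) is alkylated with 11 to the phosphonium triflate F19, which the second equivalent deprotonates to the substituted stabilised ylide F20. Its Wittig reaction with 15 (toluene, 80 °C) should be more E-selective for a trisubstituted enoate and gives 16.

## Further compounds

F1 | step 14 | dimethyl (4R,5R)-5-acetyl-4-(tert-butyldimethylsilyloxy)-2-(dimethoxyphosphoryl)heptanedioate | COC(=O)C(C[C@@H](O[Si](C)(C)C(C)(C)C)[C@@H](CC(=O)OC)C(C)=O)P(=O)(OC)OC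
F2 | step 14 | tert-butyldimethylsilyl enol ether of F1 (C5=C6) | COC(=O)C(C[C@@H](O[Si](C)(C)C(C)(C)C)[C@@H](CC(=O)OC)C(=C)O[Si](C)(C)C(C)(C)C)P(=O)(OC)OC
F3 | step 14 | acyclic C6 ketone with (4R)-formyl group and but-3-enyl chain on C4 | COC(=O)C(C[C@@H](O[Si](C)(C)C(C)(C)C)[C@@H](CC(=O)OC)C(=O)C[C@H](C=O)CCC=C)P(=O)(OC)OC
F4 | step 14 | C15 alcohol from F3 | COC(=O)C(C[C@@H](O[Si](C)(C)C(C)(C)C)[C@@H](CC(=O)OC)C(=O)C[C@H](CO)CCC=C)P(=O)(OC)OC
F5 | step 14 | C15 tert-butyldiphenylsilyl ether of F4 | COC(=O)C(C[C@@H](O[Si](C)(C)C(C)(C)C)[C@@H](CC(=O)OC)C(=O)C[C@H](CO[Si](c1ccccc1)(c1ccccc1)C(C)(C)C)CCC=C)P(=O)(OC)OC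
F6 | step 14 | acyclic C8 hydroxy C6 ketone from F5 | COC(=O)C(C[C@@H](O)[C@@H](CC(=O)OC)C(=O)C[C@H](CO[Si](c1ccccc1)(c1ccccc1)C(C)(C)C)CCC=C)P(=O)(OC)OC
F7 | step 14 | acyclic (6R)-hydroxy C8 acetate | COC(=O)C(C[C@@H](OC(C)=O)[C@@H](CC(=O)OC)[C@H](O)C[C@H](CO[Si](c1ccccc1)(c1ccccc1)C(C)(C)C)CCC=C)P(=O)(OC)OC
F8 | step 14 | acyclic 6,12-lactone with C8 acetate, C10 phosphonate and terminal alkene | COC(=O)C(C[C@@H](OC(C)=O)[C@H]1CC(=O)O[C@@H]1C[C@H](CO[Si](c2ccccc2)(c3ccccc3)C(C)(C)C)CCC=C)P(=O)(OC)OC
F9 | step 14 | C1 aldehyde from F8 | COC(=O)C(C[C@@H](OC(C)=O)[C@H]1CC(=O)O[C@@H]1C[C@H](CO[Si](c2ccccc2)(c3ccccc3)C(C)(C)C)CCC=O)P(=O)(OC)OC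
F10 | step 18 | (6R)-alcohol of 25 with C8 silyl ether kept | CC(C)(C)[Si](c2ccccc2)(c3ccccc3)OC[C@@H]1CC/C=C(/C(=O)OC)C[C@@H](O[Si](C)(C)C(C)(C)C)[C@@H](CC(=O)OC)[C@H](O)C1
F11 | step 18 | 6,12-lactone with C8 tert-butyldimethylsilyl ether | C1C(=O)O[C@@H]2C[C@H](CO[Si](c3ccccc3)(c4ccccc4)C(C)(C)C)CC/C=C(/C(=O)OC)C[C@@H](O[Si](C)(C)C(C)(C)C)[C@@H]12
F12 | step 18 | C13 dimethylamino Mannich base of F11 (C11 epimers) | CN(C)CC1C(=O)O[C@@H]2C[C@H](CO[Si](c3ccccc3)(c4ccccc4)C(C)(C)C)CC/C=C(/C(=O)OC)C[C@@H](O[Si](C)(C)C(C)(C)C)[C@@H]12
F13 | step 18 | trimethylammonium iodide from F12 | C[N+](C)(C)CC1C(=O)O[C@@H]2C[C@H](CO[Si](c3ccccc3)(c4ccccc4)C(C)(C)C)CC/C=C(/C(=O)OC)C[C@@H](O[Si](C)(C)C(C)(C)C)[C@@H]12.[I-]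
F14 | step 18 | α-methylene lactone with C8 tert-butyldimethylsilyl ether | C=C1C(=O)O[C@@H]2C[C@H](CO[Si](c3ccccc3)(c4ccccc4)C(C)(C)C)CC/C=C(/C(=O)OC)C[C@@H](O[Si](C)(C)C(C)(C)C)[C@@H]12
F15 | step 19 | (6R)-hydroxy C8 4-oxopentanoate of ring A | CC(C)(C)[Si](c2ccccc2)(c3ccccc3)OC[C@@H]1CC/C=C(/C(=O)OC)C[C@@H](OC(=O)CCC(C)=O)[C@@H](CC(=O)OC)[C@H](O)C1
F16 | step 19 | 6,12-lactone with C8 4-oxopentanoate | C1C(=O)O[C@@H]2C[C@H](CO[Si](c3ccccc3)(c4ccccc4)C(C)(C)C)CC/C=C(/C(=O)OC)C[C@@H](OC(=O)CCC(C)=O)[C@@H]12
F17 | step 7 | methyl 4-(tert-butyldimethylsilyloxy)-3-ethynyl-5-oxopentanoate (C9 aldehyde from 9) | O=C[C@@H](O[Si](C)(C)C(C)(C)C)[C@@H](CC(=O)OC)C#C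
F18 | step 7 | alkylidene phosphonoacetate with C9=C10 (E/Z mixture) | COC(=O)C(=C[C@@H](O[Si](C)(C)C(C)(C)C)[C@@H](CC(=O)OC)C#C)P(=O)(OC)OC
F19 | step 10 | C10 triphenylphosphonium triflate | COC(=O)C(C[C@@H](O[Si](C)(C)C(C)(C)C)[C@@H](CC(=O)OC)C#C)[P+](c1ccccc1)(c1ccccc1)c1ccccc1.[O-]S(=O)(=O)C(F)(F)F
F20 | step 10 | C10 stabilised triphenylphosphorane | COC(=O)C(C[C@@H](O[Si](C)(C)C(C)(C)C)[C@@H](CC(=O)OC)C#C)=P(c1ccccc1)(c1ccccc1)c1ccccc1
A1 | alternative 1 | ten-membered 6,12-lactone with exocyclic C4=C15 methylene and C8 4-methoxybenzyl ether | C1C(=O)O[C@@H]2CC(=C)CC/C=C(/C(=O)OC)C[C@@H](OCc3ccc(OC)cc3)[C@@H]12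
A2 | alternative 1 | seco C6 aldehyde with allylsilane (C15–SiMe3, C4=C5) and C8 4-methoxybenzyl ether | C[Si](C)(C)CC(=C)CC/C=C(/C(=O)OC)C[C@@H](OCc1ccc(OC)cc1)[C@@H](CC(=O)OC)C=O
A3 | alternative 2 | ten-membered C6 trimethylsilyl enol ether with ring-cis C1=C10 alkene and C8 4-methoxybenzyl ether | C[Si](C)(C)O/C1=C\[C@H](OCc2ccc(OC)cc2)C/C(CO[Si](C)(C)C(C)(C)C)=C\CC[C@@H](CO[Si](C)(C)C(C)(C)C)C1
A4 | alternative 2 | cis-dialkenylcyclohexanol: C6 carbinol with (E)-2-(4-methoxybenzyloxy)ethenyl group, C1 with 3-silyloxyprop-1-en-2-yl group, C4 with silyloxymethyl group | O[C@]1(/C=C/OCc2ccc(OC)cc2)C[C@H](CO[Si](C)(C)C(C)(C)C)CC[C@H]1C(=C)CO[Si](C)(C)C(C)(C)C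
A5 | alternative 3 | ten-membered carbocycle fused to the 6,12-lactone with C3 phenylsulfonyl group (C3 epimers) | C1C(=O)O[C@@H]2C[C@H](COCc3ccc(OC)cc3)C(S(=O)(=O)c3ccccc3)C/C=C(/C(=O)OC)C[C@@H](O[Si](C)(C)C(C)(C)C)[C@@H]12
A6 | alternative 3 | twelve-membered lactone: C2 allylic ester of the C3 (phenylsulfonyl)acetate unit, fused to the 6,12-lactone | C1C(=O)O[C@@H]2C[C@H](COCc3ccc(OC)cc3)C(S(=O)(=O)c3ccccc3)C(=O)OC/C=C(/C(=O)OC)C[C@@H](O[Si](C)(C)C(C)(C)C)[C@@H]12
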